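**Plan**

- Numbering and enabling feature: carbons C1–C25 follow the target SMILES. Ring A is C9, C10, C12, C13, C14, C23; ring B is C6–C9, C23, C24, C25; ring C is C2–C6, C25, C24. Ring C is a cyclohept-4-ene whose sp2 carbon C2 lies between C3 and C24 and whose bridgehead alkene C5=C6 is the central bond of a 2-substituted butadiene C4=C5–C6=C25. This is the retron of an oxyallyl-plus-diene (4+3) cycloaddition with the diene tethered through C6.
- Retrosynthesis: the O–Si bond and C1=C2 are cut first, then C3–C4 and C24–C25 together, which leaves a chloromethyl ketone on ring A. C2–C3, C10–C11, C23–C24 and C8–C9 are then cut back to a 4-substituted cyclohexenone, and ring A is opened at C9–C23 and C13–C14.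
- Forward: the side chain is made from (S)-citronellol and ring A by Michael/aldol annulation with methyl vinyl ketone. The C9 arm (from chloroprene and ethylene oxide), the C23 arm and the C11 methyl are then attached, rings B and C are closed together in one cycloaddition, and C1 is added before desilylation.
- Stereochemistry: C15 comes from (S)-citronellol and the C19=C20 (E) geometry from SeO2 oxidation. C14 is set by the enamine catalyst, C23 by conjugate addition anti to the C14 substituent, and C24 in the cycloaddition under control of C23.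

Key step: step 15

Assumption: the (S)-configured diarylprolinol ether is taken to shield the enamine face as in the usual model, which gives the (14S) centre; if the sense proved opposite, the (R)-catalyst would be used.

**Route**

Step 1
Reactants: 1 (S)-citronellol
Product: 2 (S)-3,7-dimethyloct-6-en-1-yl acetate
Conditions: Ac2O, pyridine, DMAP (cat.), CH2Cl2, 0 → 23 °C
Reagents that add atoms: acetic anhydride, CC(=O)OC(C)=O
Why: DMAP-catalysed acetylation masks the primary hydroxyl so that it stays distinct from the allylic hydroxyl introduced next.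

Step 2
Reactants: 2 (S)-3,7-dimethyloct-6-en-1-yl acetate
Product: 3 (3S,6E)-8-hydroxy-3,7-dimethyloct-6-en-1-yl acetate
Conditions: SeO2 (cat.), tBuOOH, salicylic acid (cat.), CH2Cl2, 23 °C; then NaBH4, MeOH, 0 °C
Reagents that add atoms: tert-butyl hydroperoxide, CC(C)(C)OO
Why: Catalytic SeO2 allylic oxidation (ene reaction then [2,3]-sigmatropic shift) should hydroxylate the (E)-methyl group of the gem-dimethyl alkene selectively and so fix the C19=C20 (E) geometry, while the borohydride returns any over-oxidised enal to the alcohol.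

Step 3
Reactants: 3 (3S,6E)-8-hydroxy-3,7-dimethyloct-6-en-1-yl acetate
Product: 4 (3S,6E)-8-(tert-butyldiphenylsilyloxy)-3,7-dimethyloct-6-en-1-yl acetate
Conditions: TBDPSCl, imidazole, DMF, 23 °C
Reagents that add atoms: tert-butyldiphenylsilyl chloride, CC(C)(C)[Si](Cl)(c1ccccc1)c1ccccc1
Why: Imidazole-mediated silylation gives a primary allylic TBDPS ether that should survive the Lewis-acidic, basic and CsF steps ahead and still fall to Bu4NF at the end.

Step 4
Reactants: 4 (3S,6E)-8-(tert-butyldiphenylsilyloxy)-3,7-dimethyloct-6-en-1-yl acetate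
Product: 5 (3S,6E)-8-(tert-butyldiphenylsilyloxy)-3,7-dimethyloct-6-en-1-ol
Conditions: K2CO3 (cat.), MeOH, 23 °C
Reagents that add atoms: none
Why: Base-catalysed transesterification removes the acetate and leaves the silyl ether untouched.

Step 5
Reactants: 5 (3S,6E)-8-(tert-butyldiphenylsilyloxy)-3,7-dimethyloct-6-en-1-ol
Product: 6 (3S,6E)-8-(tert-butyldiphenylsilyloxy)-3,7-dimethyloct-6-enal
Conditions: TEMPO (10 mol%), PhI(OAc)2, CH2Cl2, 23 °C
Reagents that add atoms: none
Why: Oxoammonium-mediated oxidation stops at the aldehyde and does not touch the trisubstituted alkene or the non-epimerisable C15 centre.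

Step 6
Reactants: 6 (3S,6E)-8-(tert-butyldiphenylsilyloxy)-3,7-dimethyloct-6-enal; 7 methyl vinyl ketone
Product: 9 (4S)-4-[(2S,5E)-7-(tert-butyldiphenylsilyloxy)-6-methylhept-5-en-2-yl]cyclohex-2-en-1-one, via keto aldehyde 8 (not isolated)
Conditions: (S)-2-[methoxy(diphenyl)methyl]pyrrolidine (5 mol%), ethyl 3,4-dihydroxybenzoate (20 mol%), neat, 4 °C; then LiOH (cat.), iPrOH, 23 °C
Reagents that add atoms: none
Why: Enamine-catalysed Michael addition (C13–C14) followed by intramolecular aldol condensation (C9=C23), a Robinson-type annulation, closes ring A, and C14 is set by the catalyst, whose diarylmethyl group shields one face of the E-enamine so that the enone adds to the other and overrides the weak bias of C15.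

Step 7
Reactants: 9 (4S)-4-[(2S,5E)-7-(tert-butyldiphenylsilyloxy)-6-methylhept-5-en-2-yl]cyclohex-2-en-1-one
Product: 10 (4S)-2-iodo-4-[(2S,5E)-7-(tert-butyldiphenylsilyloxy)-6-methylhept-5-en-2-yl]cyclohex-2-en-1-one
Conditions: I2, pyridine, CH2Cl2, 0 → 23 °C
Reagents that add atoms: iodine, II
Why: Pyridine-mediated α-iodination of an enone (conjugate addition of pyridine, iodination of the enolate, elimination) is selective for the enone α-carbon C9 and leaves the isolated trisubstituted alkene alone.

Step 8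
Reactants: 11 chloroprene; 12 ethylene oxide
Product: 14 3-methylenepent-4-en-1-ol, via dienyl Grignard reagent 13 (not isolated)
Conditions: Mg, ZnCl2 (cat.), BrCH2CH2Br (cat.), THF, reflux; then CuI (5 mol%), ethylene oxide, −30 → 0 °C
Reagents that add atoms: none
Why: Buta-1,3-dien-2-ylmagnesium chloride opens the epoxide under copper catalysis at the dienyl carbon, a known entry to 2-substituted butadienes that supplies C4–C8 and C25.

Step 9
Reactants: 14 3-methylenepent-4-en-1-ol
Product: 15 5-iodo-3-methylenepent-1-ene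
Conditions: I2, PPh3, imidazole, CH2Cl2, 0 °C (BHT, used at once)
Reagents that add atoms: iodine, II
Why: Appel-type iodination converts the primary alcohol through its alkoxyphosphonium salt under neutral conditions that spare the diene.

Step 10
Reactants: 10 (4S)-2-iodo-4-[(2S,5E)-7-(tert-butyldiphenylsilyloxy)-6-methylhept-5-en-2-yl]cyclohex-2-en-1-one; 15 5-iodo-3-methylenepent-1-ene
Product: 17 (4S)-2-(3-methylenepent-4-en-1-yl)-4-[(2S,5E)-7-(tert-butyldiphenylsilyloxy)-6-methylhept-5-en-2-yl]cyclohex-2-en-1-one, via alkylzinc iodide 16 (not isolated)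
Conditions: Zn dust, LiCl, THF, 25 °C; then 10, Pd(dba)2 (5 mol%), P(2-furyl)3 (10 mol%), THF/DMF, 25 °C
Reagents that add atoms: none
Why: Negishi coupling (oxidative addition of the alkenyl C–I bond to zerovalent palladium, transmetalation from zinc, reductive elimination) is an established way to α-alkylate enones through their α-iodides and forms C8–C9 without touching C14.

Step 11
Reactants: 17 (4S)-2-(3-methylenepent-4-en-1-yl)-4-[(2S,5E)-7-(tert-butyldiphenylsilyloxy)-6-methylhept-5-en-2-yl]cyclohex-2-en-1-one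
Product: 18 methyl {(1S,6S)-3-(tert-butyldimethylsilyloxy)-2-(3-methylenepent-4-en-1-yl)-6-[(2S,5E)-7-(tert-butyldiphenylsilyloxy)-6-methylhept-5-en-2-yl]cyclohex-2-en-1-yl}acetate
Conditions: CH2=C(OMe)OSiMe2tBu (1.5 equiv), Ph3CSbCl6 (5 mol%), CH2Cl2, −78 °C; pyridine quench
Reagents that add atoms: 1-(tert-butyldimethylsilyloxy)-1-methoxyethene, C=C(OC)O[Si](C)(C)C(C)(C)C
Why: In this Mukaiyama–Michael addition the ketene silyl acetal should attack C23 on the face anti to the C14 substituent (trans-3,4 product), and silyl transfer keeps the enolate as the regiodefined C9=C10 silyl enol ether.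

Step 12
Reactants: 18 methyl {(1S,6S)-3-(tert-butyldimethylsilyloxy)-2-(3-methylenepent-4-en-1-yl)-6-[(2S,5E)-7-(tert-butyldiphenylsilyloxy)-6-methylhept-5-en-2-yl]cyclohex-2-en-1-yl}acetate
Product: 19 methyl {(1S,6S)-2-(3-methylenepent-4-en-1-yl)-3-(trifluoromethylsulfonyloxy)-6-[(2S,5E)-7-(tert-butyldiphenylsilyloxy)-6-methylhept-5-en-2-yl]cyclohex-2-en-1-yl}acetate
Conditions: CsF, PhNTf2, DME, 23 °C
Reagents that add atoms: N-phenylbis(trifluoromethanesulfonimide), O=S(=O)(N(c1ccccc1)S(=O)(=O)C(F)(F)F)C(F)(F)F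
Why: Fluoride cleaves the silyl enol ether far faster than the alkyl TBDPS ether, and the caesium enolate is O-sulfonylated in place, so the alkene position fixed in step 11 is carried into the enol triflate.

Step 13
Reactants: 19 methyl {(1S,6S)-2-(3-methylenepent-4-en-1-yl)-3-(trifluoromethylsulfonyloxy)-6-[(2S,5E)-7-(tert-butyldiphenylsilyloxy)-6-methylhept-5-en-2-yl]cyclohex-2-en-1-yl}acetate
Product: 20 methyl {(1S,6S)-3-methyl-2-(3-methylenepent-4-en-1-yl)-6-[(2S,5E)-7-(tert-butyldiphenylsilyloxy)-6-methylhept-5-en-2-yl]cyclohex-2-en-1-yl}acetate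
Conditions: Me2CuLi (from CuI and MeLi), THF, −20 → 0 °C
Reagents that add atoms: lithium dimethylcuprate, [Li+].C[Cu-]C
Why: Cuprate coupling of an enol triflate replaces OTf by methyl (C11) with retention of the C9=C10 position, and neither the ester nor the diene reacts with the cuprate at this temperature.

Step 14
Reactants: 20 methyl {(1S,6S)-3-methyl-2-(3-methylenepent-4-en-1-yl)-6-[(2S,5E)-7-(tert-butyldiphenylsilyloxy)-6-methylhept-5-en-2-yl]cyclohex-2-en-1-yl}acetate
Product: 21 1-chloro-3-{(1S,6S)-3-methyl-2-(3-methylenepent-4-en-1-yl)-6-[(2S,5E)-7-(tert-butyldiphenylsilyloxy)-6-methylhept-5-en-2-yl]cyclohex-2-en-1-yl}propan-2-one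
Conditions: ICH2Cl, MeLi·LiBr, THF, −78 °C; sat. NH4Cl at −78 °C
Reagents that add atoms: chloroiodomethane, ClCI
Why: Chloromethyllithium formed by iodine–lithium exchange adds to the ester to give a tetrahedral lithium adduct that is stable at −78 °C and collapses to the chloromethyl ketone only on quenching, a known one-carbon homologation of esters that installs C3.

Step 15
Reactants: 21 1-chloro-3-{(1S,6S)-3-methyl-2-(3-methylenepent-4-en-1-yl)-6-[(2S,5E)-7-(tert-butyldiphenylsilyloxy)-6-methylhept-5-en-2-yl]cyclohex-2-en-1-yl}propan-2-one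
Product: 23 silyl-protected bridged tricyclic C2 ketone (14S,15S,23R,24S; C5=C6 bridgehead alkene), via oxyallyl cation 22 (not isolated)
Conditions: Et3N (3 equiv), CF3CH2OH (0.01 M), 23 → 50 °C
Reagents that add atoms: none
Why: Triethylamine enolises the ketone toward C24 and, in the ionising solvent, chloride leaves C3 to give the oxyallyl cation C3–C2(O)–C24, which is trapped by the s-cis form of the tethered butadiene with formation of C3–C4 and C24–C25, either in concert or by C24–C25 bonding followed by ring closure. The closest known reaction type is the base-induced (4+3) cycloaddition of α-halo ketones with dienes in fluorinated alcohols, including its intramolecular type 2 form in which the diene is tethered through its 2-position. Ring C closes as the new cycloheptenone by union of the three cation carbons with the four diene carbons, and ring B closes as a seven-membered ring across the four-atom tether C23–C9–C8–C7 through the C24–C25 bond, which leaves the former central diene bond as the bridgehead alkene C5=C6. The new centre C24 is controlled by C23: the diene can reach only the face of the cation terminus on which C9 sits, and the rotamer about C23–C24 that keeps the C23–H bond near the cation plane on the C2 side (least allylic strain) turns C14 away from the forming ketone bridge, which corresponds to the (24S) configuration. The step needs regioselectivity, secured by the short tether that lets only the proximal diene terminus C25 reach C24, and chemoselectivity over the C9=C10 alkene, which is expected because the diene offers a cyclic six-electron pathway whereas capture by the ring A alkene would have to pass through a tertiary cation to a strained fused cyclopentanone; high dilution suppresses intermolecular capture.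

Step 16
Reactants: 23 silyl-protected bridged tricyclic C2 ketone (14S,15S,23R,24S; C5=C6 bridgehead alkene)
Product: 24 tert-butyldiphenylsilyl ether of the target (C1=C2 exocyclic methylene in place)
Conditions: Zn, CH2Br2, TiCl4, THF, −40 → 5 °C (aged); then 23, CH2Cl2, 23 °C
Reagents that add atoms: dibromomethane, BrCBr
Why: Takai–Lombardo methylenation uses a non-basic zinc/titanium gem-dimetallic reagent suited to hindered, enolisable ketones, so C24 next to the carbonyl should not epimerise.

Step 17
Reactants: 24 tert-butyldiphenylsilyl ether of the target (C1=C2 exocyclic methylene in place)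
Product: 25 target allylic alcohol CNP0289180.1 (14S,15S,23R,24S; 19E)
Conditions: Bu4NF, THF, 23 °C
Reagents that add atoms: none
Why: Fluoride cleaves the Si–O bond and leaves the three alkene types and all four stereocentres untouched.

**Compound list**

1 | (S)-citronellol | OCC[C@@H](C)CCC=C(C)C | starting material
2 | (S)-3,7-dimethyloct-6-en-1-yl acetate | CC(=O)OCC[C@@H](C)CCC=C(C)C | intermediate
3 | (3S,6E)-8-hydroxy-3,7-dimethyloct-6-en-1-yl acetate | CC(=O)OCC[C@@H](C)CC/C=C(\C)CO | intermediate
4 | (3S,6E)-8-(tert-butyldiphenylsilyloxy)-3,7-dimethyloct-6-en-1-yl acetate | CC(=O)OCC[C@@H](C)CC/C=C(\C)CO[Si](c1ccccc1)(c1ccccc1)C(C)(C)C | intermediate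
5 | (3S,6E)-8-(tert-butyldiphenylsilyloxy)-3,7-dimethyloct-6-en-1-ol | OCC[C@@H](C)CC/C=C(\C)CO[Si](c1ccccc1)(c1ccccc1)C(C)(C)C | intermediate
6 | (3S,6E)-8-(tert-butyldiphenylsilyloxy)-3,7-dimethyloct-6-enal | O=CC[C@@H](C)CC/C=C(\C)CO[Si](c1ccccc1)(c1ccccc1)C(C)(C)C | intermediate
7 | methyl vinyl ketone | CC(=O)C=C | starting material
8 | (2S,3S,6E)-8-(tert-butyldiphenylsilyloxy)-3,7-dimethyl-2-(3-oxobutyl)oct-6-enal (keto aldehyde) | CC(=O)CC[C@H](C=O)[C@@H](C)CC/C=C(\C)CO[Si](c1ccccc1)(c1ccccc1)C(C)(C)C | intermediate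
9 | (4S)-4-[(2S,5E)-7-(tert-butyldiphenylsilyloxy)-6-methylhept-5-en-2-yl]cyclohex-2-en-1-one | O=C1CC[C@@H]([C@@H](C)CC/C=C(\C)CO[Si](c2ccccc2)(c2ccccc2)C(C)(C)C)C=C1 | intermediate
10 | (4S)-2-iodo-4-[(2S,5E)-7-(tert-butyldiphenylsilyloxy)-6-methylhept-5-en-2-yl]cyclohex-2-en-1-one | O=C1CC[C@@H]([C@@H](C)CC/C=C(\C)CO[Si](c2ccccc2)(c2ccccc2)C(C)(C)C)C=C1I | intermediate
11 | chloroprene (2-chlorobuta-1,3-diene) | C=CC(Cl)=C | starting material
12 | ethylene oxide | C1CO1 | starting material
13 | buta-1,3-dien-2-ylmagnesium chloride | C=CC(=C)[Mg]Cl | intermediate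
14 | 3-methylenepent-4-en-1-ol | C=CC(=C)CCO | intermediate
15 | 5-iodo-3-methylenepent-1-ene | C=CC(=C)CCI | intermediate
16 | (3-methylenepent-4-en-1-yl)zinc iodide | C=CC(=C)CC[Zn]I | intermediate
17 | (4S)-2-(3-methylenepent-4-en-1-yl)-4-[(2S,5E)-7-(tert-butyldiphenylsilyloxy)-6-methylhept-5-en-2-yl]cyclohex-2-en-1-one | O=C1CC[C@@H]([C@@H](C)CC/C=C(\C)CO[Si](c2ccccc2)(c2ccccc2)C(C)(C)C)C=C1CCC(=C)C=C | intermediate
18 | methyl {(1S,6S)-3-(tert-butyldimethylsilyloxy)-2-(3-methylenepent-4-en-1-yl)-6-[(2S,5E)-7-(tert-butyldiphenylsilyloxy)-6-methylhept-5-en-2-yl]cyclohex-2-en-1-yl}acetate | C=CC(=C)CCC1=C(O[Si](C)(C)C(C)(C)C)CC[C@@H]([C@@H](C)CC/C=C(\C)CO[Si](c2ccccc2)(c2ccccc2)C(C)(C)C)[C@@H]1CC(=O)OC | intermediate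
19 | methyl {(1S,6S)-2-(3-methylenepent-4-en-1-yl)-3-(trifluoromethylsulfonyloxy)-6-[(2S,5E)-7-(tert-butyldiphenylsilyloxy)-6-methylhept-5-en-2-yl]cyclohex-2-en-1-yl}acetate | C=CC(=C)CCC1=C(OS(=O)(=O)C(F)(F)F)CC[C@@H]([C@@H](C)CC/C=C(\C)CO[Si](c2ccccc2)(c2ccccc2)C(C)(C)C)[C@@H]1CC(=O)OC | intermediate
20 | methyl {(1S,6S)-3-methyl-2-(3-methylenepent-4-en-1-yl)-6-[(2S,5E)-7-(tert-butyldiphenylsilyloxy)-6-methylhept-5-en-2-yl]cyclohex-2-en-1-yl}acetate | C=CC(=C)CCC1=C(C)CC[C@@H]([C@@H](C)CC/C=C(\C)CO[Si](c2ccccc2)(c2ccccc2)C(C)(C)C)[C@@H]1CC(=O)OC | intermediate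
21 | 1-chloro-3-{(1S,6S)-3-methyl-2-(3-methylenepent-4-en-1-yl)-6-[(2S,5E)-7-(tert-butyldiphenylsilyloxy)-6-methylhept-5-en-2-yl]cyclohex-2-en-1-yl}propan-2-one | C=CC(=C)CCC1=C(C)CC[C@@H]([C@@H](C)CC/C=C(\C)CO[Si](c2ccccc2)(c2ccccc2)C(C)(C)C)[C@@H]1CC(=O)CCl | intermediate
22 | oxyallyl cation (zwitterion) C3–C2(O)–C24 derived from 21 | C=CC(=C)CCC1=C(C)CC[C@@H]([C@@H](C)CC/C=C(\C)CO[Si](c2ccccc2)(c2ccccc2)C(C)(C)C)[C@@H]1C=C([O-])[CH2+] | intermediate
23 | silyl-protected bridged tricyclic C2 ketone (14S,15S,23R,24S; C5=C6 bridgehead alkene) | O=C1CCC=C2CCC3=C(C)CC[C@@H]([C@@H](C)CC/C=C(\C)CO[Si](c4ccccc4)(c4ccccc4)C(C)(C)C)[C@@H]3[C@@H]1C2 | intermediate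
24 | tert-butyldiphenylsilyl ether of the target | C=C1CCC=C2CCC3=C(C)CC[C@@H]([C@@H](C)CC/C=C(\C)CO[Si](c4ccccc4)(c4ccccc4)C(C)(C)C)[C@@H]3[C@@H]1C2 | intermediate
25 | CNP0289180.1 (14S,15S,23R,24S; 19E) | C=C1CCC=C2CCC3=C(C)CC[C@@H]([C@@H](C)CC/C=C(\C)CO)[C@@H]3[C@@H]1C2 | target

**Step count**

Total: 17 steps. Longest linear sequence: 15 steps (steps 1–7 and 10–17 from (S)-citronellol); steps 8 and 9 form the two-step side branch.

**Steps most likely to fail and fallbacks**

Step 15. The cation may be captured by the electron-rich C9=C10 alkene or by the solvent before the diene closes, or the facial preference at C24 may be weak. The fallback sets out from enol triflate 19 and postpones the methylation, so that the ring A alkene is deactivated by the triflate during the cycloaddition. Chloromethylation of the ester of 19 (ICH2Cl, MeLi·LiBr, −78 °C) should give the chloromethyl ketone enol triflate F1. Et3N in CF3CH2OH would then carry out the same (4+3) closure to the bridged ketone enol triflate F2. Cuprate methylation of F2 (Me2CuLi, −40 °C, where the hindered saturated ketone is expected to be spared) rejoins the route at 23.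

Step 10. The dienyl iodide and its zinc reagent may oligomerise, and the free diene may divert the palladium catalyst, so that reduction of the iodoenone competes with coupling. The fallback sets out from iodoenone 10 and carries the diene in masked form. Negishi coupling of 10 with [4-(trimethylsilyl)but-3-yn-1-yl]zinc iodide under the same catalyst should give the silylalkynyl enone F3. K2CO3 in MeOH removes the alkynyl silyl group to give the terminal alkyne F4. Enyne cross-metathesis of F4 with ethylene (1 atm, second-generation Grubbs catalyst, CH2Cl2) then builds the 2-substituted butadiene and rejoins the route at 17; steps 8 and 9 are no longer needed.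

Step 11. Addition to the α-branched, β-hindered enone may be sluggish, the Lewis acid may oligomerise the diene, or the silyl enol ether may be lost and with it the regiochemical memory needed for step 12. The fallback sets out from enone 17 and replaces the Lewis-acid route by a cuprate route with direct enolate triflation. Conjugate addition of [(Z)-EtOCH=CH]2CuLi to 17, again anti to the C14 substituent, followed by trapping of the lithium enolate with PhNTf2, should give the ethoxyvinyl enol triflate F5. Me2CuLi converts F5 into the C10-methyl enol ether F6. Mild acid hydrolysis (PPTS, wet acetone) unmasks the C2 aldehyde F7. Chloromethyllithium at −78 °C adds to F7 to give the chlorohydrin F8, and Dess–Martin oxidation of F8 rejoins the route at chloromethyl ketone 21.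

**Further compounds**

F1 | step 15 | 1-chloro-3-{(1S,6S)-2-(3-methylenepent-4-en-1-yl)-3-(trifluoromethylsulfonyloxy)-6-[(2S,5E)-7-(tert-butyldiphenylsilyloxy)-6-methylhept-5-en-2-yl]cyclohex-2-en-1-yl}propan-2-one | C=CC(=C)CCC1=C(OS(=O)(=O)C(F)(F)F)CC[C@@H]([C@@H](C)CC/C=C(\C)CO[Si](c2ccccc2)(c2ccccc2)C(C)(C)C)[C@@H]1CC(=O)CCl
F2 | step 15 | bridged tricyclic C2 ketone carrying the C10 enol triflate in place of the C10 methyl | O=C1CCC=C2CCC3=C(OS(=O)(=O)C(F)(F)F)CC[C@@H]([C@@H](C)CC/C=C(\C)CO[Si](c4ccccc4)(c4ccccc4)C(C)(C)C)[C@@H]3[C@@H]1C2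
F3 | step 10 | (4S)-2-[4-(trimethylsilyl)but-3-yn-1-yl]-4-[(2S,5E)-7-(tert-butyldiphenylsilyloxy)-6-methylhept-5-en-2-yl]cyclohex-2-en-1-one | O=C1CC[C@@H]([C@@H](C)CC/C=C(\C)CO[Si](c2ccccc2)(c2ccccc2)C(C)(C)C)C=C1CCC#C[Si](C)(C)C
F4 | step 10 | (4S)-2-(but-3-yn-1-yl)-4-[(2S,5E)-7-(tert-butyldiphenylsilyloxy)-6-methylhept-5-en-2-yl]cyclohex-2-en-1-one | O=C1CC[C@@H]([C@@H](C)CC/C=C(\C)CO[Si](c2ccccc2)(c2ccccc2)C(C)(C)C)C=C1CCC#C
F5 | step 11 | enol triflate of ring A carrying a (Z)-2-ethoxyvinyl group on C23 | C=CC(=C)CCC1=C(OS(=O)(=O)C(F)(F)F)CC[C@@H]([C@@H](C)CC/C=C(\C)CO[Si](c2ccccc2)(c2ccccc2)C(C)(C)C)[C@@H]1/C=C\OCC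
F6 | step 11 | C10-methyl ring A diene carrying a (Z)-2-ethoxyvinyl group on C23 | C=CC(=C)CCC1=C(C)CC[C@@H]([C@@H](C)CC/C=C(\C)CO[Si](c2ccccc2)(c2ccccc2)C(C)(C)C)[C@@H]1/C=C\OCC
F7 | step 11 | {(1S,6S)-3-methyl-2-(3-methylenepent-4-en-1-yl)-6-[(2S,5E)-7-(tert-butyldiphenylsilyloxy)-6-methylhept-5-en-2-yl]cyclohex-2-en-1-yl}acetaldehyde | C=CC(=C)CCC1=C(C)CC[C@@H]([C@@H](C)CC/C=C(\C)CO[Si](c2ccccc2)(c2ccccc2)C(C)(C)C)[C@@H]1CC=O
F8 | step 11 | 1-chloro-3-{(1S,6S)-3-methyl-2-(3-methylenepent-4-en-1-yl)-6-[(2S,5E)-7-(tert-butyldiphenylsilyloxy)-6-methylhept-5-en-2-yl]cyclohex-2-en-1-yl}propan-2-ol (both carbinol epimers) | C=CC(=C)CCC1=C(C)CC[C@@H]([C@@H](C)CC/C=C(\C)CO[Si](c2ccccc2)(c2ccccc2)C(C)(C)C)[C@@H]1CC(O)CCl
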